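**Plan**
1. Labels: ring A = C1(OAc)–C2–C3(CH3,OAc)–C4–C5(H)–C16; ring B = C5–C6–C7(=O)–C8–C16; ring C = C8=C9–C10–C11–N12–C13–C14–C15–C16; β is the ring A face carrying C6 and C8, α the face of H-5 and C15.
2. Cuts: the C8=C9 enone goes back to a C8 tertiary alcohol beside the C7 ketone and then to a C7=C8 alkene; ring C is cut at N12–C13 (sulfonamide N-alkylation) and C8–C9 (B-alkyl Suzuki coupling of a C8 enol triflate); ring A is cut at C16–C1 and C5–C4 ([4+2]); C16–C15 is cut by a Suzuki coupling on 2-iodocyclopentenone.
3. Forward order: ring B is bought as cyclopentenone, then ring A by cycloaddition, the ring A oxygens, the C9–C11 arm, ring C (azonane), the N-formyl group and last the ring B enone.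
4. Enabling feature: the quaternary carbon C16 and the ring-fusion CH C5 are neighbours shared by rings A and B, so they can be the α- and β-carbons of a 2-alkylcyclopent-2-enone that takes up a 3-methyl-1,1-dioxygenated butadiene supplying C1–C4, with oxygen at C1 and methyl at C3.
5. Stereochemistry: C5/C16 cis from suprafacial cycloaddition, absolute sense from the chiral Lewis acid; C1 from axial hydride delivery; C3 relayed from the C1 hydroxyl (directed epoxidation, SN2 opening at C2); the C8=C9 geometry from the nine-membered ring.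

Key step: step 5

Assumption: a 2-alkylcyclopentenone has no α-vinyl hydrogen, so the usual α-C–H···O organisation of oxazaborolidine–enone complexes is not available; the diphenylprolinol-derived catalyst is defined as the enantiomer that leaves open the enone face leading to the (3aR,7aS) cycloadduct, and a first run shows which one that is.

**Route**

Step 1
Reactants: 1 cyclopent-2-en-1-one
Product: 2 2-iodocyclopent-2-en-1-one
Conditions: I2, K2CO3, DMAP (cat.), THF/H2O, rt
Reagents that add atoms: iodine, II
Why: Amine-catalysed α-iodination of an enone (conjugate addition of DMAP, iodination of the enolate, elimination) is the standard entry to 2-iodocycloalkenones.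

Step 2
Reactants: 3 allyl alcohol (prop-2-en-1-ol)
Product: 4 tert-butyldimethyl(prop-2-en-1-yloxy)silane
Conditions: t-BuMe2SiCl, imidazole, CH2Cl2, 0 °C to rt
Reagents that add atoms: tert-butyldimethylsilyl chloride, CC(C)(C)[Si](C)(C)Cl
Why: Imidazole-promoted silylation of a primary alcohol.

Step 3
Reactants: 4 tert-butyldimethyl(prop-2-en-1-yloxy)silane; 2 2-iodocyclopent-2-en-1-one
Product: 6 2-[3-(tert-butyldimethylsilyloxy)propyl]cyclopent-2-en-1-one, via alkylborane 5 (not isolated)
Conditions: 9-BBN-H, THF, 0 °C to rt; then 2, PdCl2(dppf) (5 mol %), AsPh3, Cs2CO3, DMF/H2O, rt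
Reagents that add atoms: none
Why: Anti-Markovnikov hydroboration followed by B-alkyl Suzuki–Miyaura coupling, a pairing well established for 2-iodoenones, forms C16–C15.

Step 4
Reactants: 7 3-methylbut-2-enoic acid
Product: 9 1,1-bis(trimethylsilyloxy)-3-methylbuta-1,3-diene, via dilithium dienolate 8 (not isolated)
Conditions: LiN(iPr)2 (2.2 equiv), THF, –78 to 0 °C; then Me3SiCl, –78 °C to rt; filtration, distillation
Reagents that add atoms: chlorotrimethylsilane, C[Si](C)(C)Cl
Why: γ-Deprotonation of the lithium carboxylate and O,O-bis-silylation of the dianion (ketene acetal formation) give the vinylketene bis-silyl acetal, which has no alkene geometry to control because both oxygens carry the same group.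

Step 5
Reactants: 6 2-[3-(tert-butyldimethylsilyloxy)propyl]cyclopent-2-en-1-one; 9 1,1-bis(trimethylsilyloxy)-3-methylbuta-1,3-diene
Product: 11 (3aR,7aS)-7a-[3-(tert-butyldimethylsilyloxy)propyl]-5-methyl-3,3a,4,7a-tetrahydro-2H-indene-1,7-dione, via bis-silyl ketal cycloadduct 10 (not isolated)
Conditions: o-tolyl-oxazaborolidine from α,α-diphenylprolinol (20 mol %; catalyst antipode chosen for the (3aR,7aS) cycloadduct), AlBr3 (16 mol %), CH2Cl2, –78 to –40 °C, slow addition of 9 (1.5 equiv); then 10% aq. citric acid, THF, 0 °C
Reagents that add atoms: none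
Why: The AlBr3-activated oxazaborolidine binds the enone carbonyl of 6, and the diene then adds in an asynchronous but concerted [4+2] in which its nucleophilic CH2 terminus bonds to the enone β-carbon (C5) and its ketene acetal carbon to the α-carbon (C16); the closest known reaction type is the enantioselective Diels–Alder addition of silyloxy dienes to cyclic enones under cationic oxazaborolidine catalysis. Ring A closes by this cycloaddition, both bonds forming on one face of the ring alkene, so H-5 and the C16 side chain can only be cis. The absolute configuration of C5 and C16 is set together by the catalyst, which shields one face of the bound enone. The step needs regioselectivity, given by the matched polarisation of ketene acetal terminus and enone β-carbon, and it needs ring closure to win over a silyl-transfer Mukaiyama–Michael pathway, which low temperature, a non-polar solvent, slow diene addition and a catalyst without a nucleophilic counter-ion should favour. Mild acid then hydrolyses the bis(trimethylsilyl) ketal of 10 to the C1 ketone, which leaves the ring A enone with the methyl group on C3 and spares the primary silyl ether.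

Step 6
Reactants: 11 (3aR,7aS)-enedione
Product: 13 C8 enol triflate (C7=C8–OSO2CF3; C1 enone unchanged), via lithium enolate 12 (not isolated)
Conditions: LiN(iPr)2 (1.05 equiv), THF, –78 °C, 11 added to the base; then Comins' reagent, –78 °C
Reagents that add atoms: N-(5-chloropyridin-2-yl)bis(trifluoromethanesulfonyl)imide, Clc1ccc(nc1)N(S(=O)(=O)C(F)(F)F)S(=O)(=O)C(F)(F)F
Why: Kinetic enolisation takes the only α-hydrogens of the C8 ketone (C7), since the C1 enone has no α′-hydrogen and its γ-protons are removed far more slowly; O-triflation then masks C8 and prepares the later C8–C9 coupling.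

Step 7
Reactants: 13 C8 enol triflate
Product: 14 1β-allylic alcohol (C1–OH β, C2=C3 retained)
Conditions: NaBH4, CeCl3·7H2O, MeOH, –78 to –40 °C
Reagents that add atoms: none
Why: Luche 1,2-reduction, in which hydride should enter C1 axially from the α face, away from the pseudoaxial C8 (and its triflate) on the adjacent quaternary carbon, to give the 1β-alcohol; the enol triflate is inert.

Step 8
Reactants: 14 1β-allylic alcohol
Product: 15 2β,3β-epoxy-1β-alcohol
Conditions: VO(acac)2 (5 mol %), t-BuOOH (1.5 equiv), CH2Cl2, 0 °C to rt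
Reagents that add atoms: tert-butyl hydroperoxide, CC(C)(C)OO
Why: Hydroxyl-directed vanadium-catalysed epoxidation delivers oxygen to the C2=C3 face syn to the 1β-OH, which fixes the C3–O bond β, and the electron-poor enol triflate alkene is not epoxidised.

Step 9
Reactants: 15 2β,3β-epoxy-1β-alcohol
Product: 16 2α-phenylselanyl-1β,3β-diol
Conditions: (PhSe)2 (0.6 equiv), NaBH4, EtOH, rt; then 15, 60 °C
Reagents that add atoms: diphenyl diselenide, c1ccc(cc1)[Se][Se]c1ccccc1
Why: SN2 opening of the trisubstituted epoxide by the soft selenolate can only take place at the secondary carbon C2 (from the α face, with inversion), so C3 keeps its β oxygen as the tertiary carbinol; a selenolate is used because a hydride reagent would cleave the enol triflate.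

Step 10
Reactants: 16 2α-phenylselanyl-1β,3β-diol
Product: 17 1β,3β-diol (3α-methyl)
Conditions: Bu3SnH, AIBN (cat.), toluene, 80 °C
Reagents that add atoms: none
Why: Radical deselenation (stannyl radical removes PhSe, the C2 radical takes hydrogen from the tin hydride) turns C2 into CH2 and touches no stereocentre.

Step 11
Reactants: 17 1β,3β-diol
Product: 18 1β,3β-diacetate (C8 enol triflate retained)
Conditions: Ac2O, DMAP, Et3N, CH2Cl2, rt to 40 °C
Reagents that add atoms: acetic anhydride, CC(=O)OC(C)=O
Why: DMAP-catalysed acylation esterifies both the hindered secondary and the tertiary hydroxyl, and having C1–O acylated now prevents it from later closing a tetrahydropyran onto C13.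

Step 12
Reactants: 19 allylamine (prop-2-en-1-amine)
Product: 20 N-allyl-2-nitrobenzenesulfonamide
Conditions: 2-NO2C6H4SO2Cl, Et3N, CH2Cl2, 0 °C
Reagents that add atoms: 2-nitrobenzenesulfonyl chloride, O=[N+]([O-])c1ccccc1S(=O)(=O)Cl
Why: Sulfonylation of a primary amine gives the acidic N–H sulfonamide needed for the Fukuyama-type ring closure.

Step 13
Reactants: 20 N-allyl-2-nitrobenzenesulfonamide; 18 1β,3β-diacetate enol triflate
Product: 22 C8-[3-(2-nitrobenzenesulfonylamino)propyl] C7=C8 alkene (diacetate and silyl ether retained), via alkylborane 21 (not isolated)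
Conditions: 9-BBN-H (2.2 equiv), THF, rt; then 18, PdCl2(dppf) (10 mol %), AsPh3, Cs2CO3, DMF/H2O, rt to 40 °C
Reagents that add atoms: none
Why: B-alkyl Suzuki–Miyaura coupling of the enol triflate forms C8–C9 and brings in C9–C11 with the nitrogen; the acetates tolerate the mild aqueous carbonate, and since no hydride step follows the nitro group is safe.

Step 14
Reactants: 22 silyl ether sulfonamide
Product: 23 primary alcohol (C13–OH)
Conditions: HF·pyridine, pyridine/THF, 0 °C to rt
Reagents that add atoms: none
Why: Buffered fluoride cleaves the primary silyl ether and leaves the acid-sensitive tertiary acetate alone.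

Step 15
Reactants: 23 primary alcohol
Product: 24 N-(2-nitrobenzenesulfonyl)azonane (ring C closed, C7=C8 alkene)
Conditions: PPh3, DIAD, toluene/THF, about 0.002 M, slow addition of 23, rt
Reagents that add atoms: none
Why: Intramolecular Fukuyama–Mitsunobu N-alkylation of the acidic sulfonamide by the primary alcohol forms N12–C13; nine-membered closures of this kind are known, and here the two arms sit on adjacent ring B atoms.

Step 16
Reactants: 24 N-sulfonyl azonane
Product: 25 secondary amine
Conditions: PhSH, K2CO3, MeCN, rt
Reagents that add atoms: none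
Why: Thiolate SNAr cleavage (via a Meisenheimer adduct) of the 2-nitrobenzenesulfonamide frees the amine without touching the acetates.

Step 17
Reactants: 25 secondary amine
Product: 26 N-formyl azonane
Conditions: HCO2Et (solvent), 55 °C
Reagents that add atoms: ethyl formate, CCOC=O
Why: Aminolysis of a formate ester N-formylates the amine far faster than it could attack the hindered acetates.

Step 18
Reactants: 26 N-formyl azonane
Product: 27 7,8-cis-diol
Conditions: OsO4 (5 mol %), N-methylmorpholine N-oxide, acetone/H2O, rt
Reagents that add atoms: osmium tetroxide, O=[Os](=O)(=O)=O; N-methylmorpholine N-oxide, C[N+]1([O-])CCOCC1; water, O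
Why: Upjohn syn-dihydroxylation of the only alkene, drawn as attack on the ring B face away from ring A; the configuration at C7 and C8 does not matter because C7 is oxidised next and C8 then becomes trigonal.

Step 19
Reactants: 27 7,8-cis-diol
Product: 28 8-hydroxy-7-ketone
Conditions: Dess–Martin periodinane, CH2Cl2, 0 °C to rt
Reagents that add atoms: none
Why: Oxidation of the secondary alcohol beside the tertiary one gives the α-hydroxy ketone and completes the move of the carbonyl from C8 to C7.

Step 20
Reactants: 28 8-hydroxy-7-ketone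
Product: 29 target CNP0137427.1
Conditions: Burgess reagent, benzene, 50 °C
Reagents that add atoms: none
Why: Burgess syn-elimination of the tertiary alcohol has β-hydrogens only on C9 (C16 is quaternary, C7 is the carbonyl), so the C8=C9 enone forms regiospecifically, and the nine-membered ring should give the cis-in-ring (E) alkene of the target.

**Compound list**
1 | cyclopent-2-en-1-one | O=C1C=CCC1 | starting material
2 | 2-iodocyclopent-2-en-1-one | O=C1CCC=C1I | intermediate
3 | allyl alcohol | C=CCO | starting material
4 | tert-butyldimethyl(prop-2-en-1-yloxy)silane | C=CCO[Si](C)(C)C(C)(C)C | intermediate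
5 | 9-[3-(tert-butyldimethylsilyloxy)propyl]-9-borabicyclo[3.3.1]nonane | CC(C)(C)[Si](C)(C)OCCCB1C2CCCC1CCC2 | intermediate (not isolated)
6 | 2-[3-(tert-butyldimethylsilyloxy)propyl]cyclopent-2-en-1-one | O=C1CCC=C1CCCO[Si](C)(C)C(C)(C)C | intermediate
7 | 3-methylbut-2-enoic acid | CC(C)=CC(=O)O | starting material
8 | dilithium 3-methylbuta-1,3-diene-1,1-diolate | [Li+].[Li+].C=C(C)C=C([O-])[O-] | intermediate (not isolated)
9 | 1,1-bis(trimethylsilyloxy)-3-methylbuta-1,3-diene | C=C(C)C=C(O[Si](C)(C)C)O[Si](C)(C)C | intermediate
10 | (3aR,7aS)-7a-[3-(tert-butyldimethylsilyloxy)propyl]-5-methyl-7,7-bis(trimethylsilyloxy)-2,3,3a,4,7,7a-hexahydro-1H-inden-1-one | C[Si](C)(C)OC1(O[Si](C)(C)C)C=C(C)C[C@H]2CCC(=O)[C@]21CCCO[Si](C)(C)C(C)(C)C | intermediate (not isolated)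
11 | (3aR,7aS)-7a-[3-(tert-butyldimethylsilyloxy)propyl]-5-methyl-3,3a,4,7a-tetrahydro-2H-indene-1,7-dione (cis-fused; C1 enone, C8 ketone) | O=C1C=C(C)C[C@H]2CCC(=O)[C@]21CCCO[Si](C)(C)C(C)(C)C | intermediate
12 | lithium C7=C8 enolate of 11 | O=C1C=C(C)C[C@H]2CC=C([O-])[C@]21CCCO[Si](C)(C)C(C)(C)C.[Li+] | intermediate (not isolated)
13 | C8 enol trifluoromethanesulfonate of 11 (C7=C8; C1 enone; 5α-H, 16α-chain) | O=C1C=C(C)C[C@H]2CC=C(OS(=O)(=O)C(F)(F)F)[C@]21CCCO[Si](C)(C)C(C)(C)C | intermediate
14 | 1β-hydroxy-C2=C3 allylic alcohol, C8 enol triflate | O[C@H]1C=C(C)C[C@H]2CC=C(OS(=O)(=O)C(F)(F)F)[C@]21CCCO[Si](C)(C)C(C)(C)C | intermediate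
15 | 2β,3β-epoxy-1β-ol (3α-methyl), C8 enol triflate | O[C@H]1[C@H]3O[C@@]3(C)C[C@H]2CC=C(OS(=O)(=O)C(F)(F)F)[C@]21CCCO[Si](C)(C)C(C)(C)C | intermediate
16 | 2α-phenylselanyl-1β,3β-diol (3α-methyl), C8 enol triflate | O[C@H]1[C@H]([Se]c3ccccc3)[C@@](C)(O)C[C@H]2CC=C(OS(=O)(=O)C(F)(F)F)[C@]21CCCO[Si](C)(C)C(C)(C)C | intermediate
17 | 1β,3β-diol (3α-methyl), C8 enol triflate | O[C@H]1C[C@@](C)(O)C[C@H]2CC=C(OS(=O)(=O)C(F)(F)F)[C@]21CCCO[Si](C)(C)C(C)(C)C | intermediate
18 | 1β,3β-diacetate (3α-methyl), C8 enol triflate | CC(=O)O[C@H]1C[C@@](C)(OC(C)=O)C[C@H]2CC=C(OS(=O)(=O)C(F)(F)F)[C@]21CCCO[Si](C)(C)C(C)(C)C | intermediate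
19 | allylamine | C=CCN | starting material
20 | N-allyl-2-nitrobenzenesulfonamide | C=CCNS(=O)(=O)c1ccccc1[N+](=O)[O-] | intermediate
21 | N-[3-(9-borabicyclo[3.3.1]nonan-9-yl)propyl]-2-nitrobenzenesulfonamide | O=[N+]([O-])c1ccccc1S(=O)(=O)NCCCB1C2CCCC1CCC2 | intermediate (not isolated)
22 | 1β,3β-diacetate with C7=C8 alkene, C8-(CH2)3NH-SO2C6H4-2-NO2 arm and C16-(CH2)3OSi(t-Bu)Me2 chain | CC(=O)O[C@H]1C[C@@](C)(OC(C)=O)C[C@H]2CC=C(CCCNS(=O)(=O)c3ccccc3[N+](=O)[O-])[C@]21CCCO[Si](C)(C)C(C)(C)C | intermediate
23 | as 22 with free C13 primary alcohol | CC(=O)O[C@H]1C[C@@](C)(OC(C)=O)C[C@H]2CC=C(CCCNS(=O)(=O)c3ccccc3[N+](=O)[O-])[C@]21CCCO | intermediate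
24 | tricyclic N12-(2-nitrobenzenesulfonyl)azonane, C7=C8 alkene, 1β,3β-diacetate | CC(=O)O[C@H]1C[C@@](C)(OC(C)=O)C[C@H]2CC=C3CCCN(S(=O)(=O)c4ccccc4[N+](=O)[O-])CCC[C@@]321 | intermediate
25 | tricyclic secondary amine (N12–H), C7=C8 alkene, 1β,3β-diacetate | CC(=O)O[C@H]1C[C@@](C)(OC(C)=O)C[C@H]2CC=C3CCCNCCC[C@@]321 | intermediate
26 | tricyclic N12-formyl azonane, C7=C8 alkene, 1β,3β-diacetate | CC(=O)O[C@H]1C[C@@](C)(OC(C)=O)C[C@H]2CC=C3CCCN(C=O)CCC[C@@]321 | intermediate
27 | 7,8-cis-diol of 26 (hydroxyls on the ring B face syn to C15 and H-5) | CC(=O)O[C@H]1C[C@@](C)(OC(C)=O)C[C@H]2C[C@H](O)[C@@]3(O)CCCN(C=O)CCC[C@@]321 | intermediate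
28 | 8-hydroxy-7-ketone | CC(=O)O[C@H]1C[C@@](C)(OC(C)=O)C[C@H]2CC(=O)[C@@]3(O)CCCN(C=O)CCC[C@@]321 | intermediate
29 | CNP0137427.1: (1S,3S,5S,16S)-1β,3β-diacetoxy-3α-methyl-N12-formyl tricycle with C7 ketone and (E)-C8=C9 | CC(=O)O[C@H]1C[C@@](C)(OC(C)=O)C[C@H]2CC(=O)/C3=C/CCN(C=O)CCC[C@@]321 | target

**Count**
Total steps: 20. Longest linear sequence: 17 steps (1 or 2, 3, 5–11, 13–20).

**Steps most likely to fail**

Step 5. The ketene acetal may hand a silyl group to the activated enone or to the catalyst, so that the reaction stops at a Mukaiyama–Michael addition without closing ring A, or runs through an achiral silyl Lewis acid and loses enantioselectivity. The fallback sets out from 6 and returns at 14, keeping the same two bond formations but lowering the diene by one oxidation level. 3-Methylbut-2-enal with Et3SiOTf and Et3N gives (E)-triethyl[(3-methylbuta-1,3-dien-1-yl)oxy]silane F1, which has no second silyloxy group to transfer. Its cycloaddition with 6 under the same chiral Lewis acid (enantiomer chosen for the C5/C16 configuration of F2) should give, by the endo rule, the 1β-triethylsilyloxy C8 ketone F2 as the only carbonyl compound. Enolisation and triflation as in step 6 give the 1β-triethylsilyloxy C8 enol triflate F3, and AcOH/THF/H2O removes the secondary triethylsilyl ether in the presence of the primary tert-butyldimethylsilyl ether to give 14. Steps 6 and 7 are then not needed.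

Step 7. Hydride may be delivered to the β face of C1 with poor selectivity, and the wrong C1 configuration would then be passed on to C3 by the directed epoxidation. The fallback sets out from 13 and returns at 14, replacing substrate control by catalyst control: reduction with a Me-CBS oxazaborolidine and catecholborane in toluene at –78 °C, using the catalyst antipode that delivers hydride to the α face (the (R)-catalyst if, as expected, the quaternary C16 flank acts as the large group). It makes no compound outside the list (F0).

Step 15. The nine-membered ring closure may lose to intermolecular N-alkylation (oligomers) or to alkylation of the reduced azodicarboxylate. The fallback sets out from 23 and returns at 24, activating carbon in a separate step and closing the ring by SN2 alkylation of the sulfonamide anion. I2, PPh3 and imidazole convert 23 into the primary iodide F4, which is added slowly to Cs2CO3 and Bu4NI in MeCN at 60 °C (about 0.002 M) to give 24.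

**Further compounds**
F1 | step 5 | (E)-triethyl[(3-methylbuta-1,3-dien-1-yl)oxy]silane | C=C(C)/C=C/O[Si](CC)(CC)CC
F2 | step 5 | endo cycloadduct: 1β-triethylsilyloxy C2=C3 alkene with C8 ketone and C16-(CH2)3OSi(t-Bu)Me2 chain | CC[Si](CC)(CC)O[C@H]1C=C(C)C[C@H]2CCC(=O)[C@]21CCCO[Si](C)(C)C(C)(C)C
F3 | step 5 | C8 enol triflate of F2 | CC[Si](CC)(CC)O[C@H]1C=C(C)C[C@H]2CC=C(OS(=O)(=O)C(F)(F)F)[C@]21CCCO[Si](C)(C)C(C)(C)C
F0 | step 7 | none | none
F4 | step 15 | C13 primary iodide corresponding to 23 | CC(=O)O[C@H]1C[C@@](C)(OC(C)=O)C[C@H]2CC=C(CCCNS(=O)(=O)c3ccccc3[N+](=O)[O-])[C@]21CCCI
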